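(All runs were computed from invented constants; the scatter is artificial.)

The green run ends at 6.43 % of its two substrates reacted and the grey run at 2.40 %, each the mean of its last 3 readings, and I read both as ends, not as slow progress.

the same everywhere: impurity 17 mM
- grey: left-handed substrate 1 M; right-handed substrate 1 M; reagent 2.2 equiv; free catalyst 2.5 mol%; run made earlier
- green: left-handed substrate 1 M; right-handed substrate 1 M; reagent 2.2 equiv; free catalyst 3.8 mol%; run made earlier
- flask: left-handed substrate 1.0 M; right-handed substrate 1.0 M; reagent 2.20 equiv; free catalyst 5 mol%; time 2.5 h

- grey (time / min: left-handed substrate / %, right-handed substrate / %): 5.00: 49.7, 50.0; 15.0: 48.9, 48.9; 25.0: 49.7, 49.3; 40.0: 49.1, 49.4; 50.0: 48.7, 48.7; 80.0: 48.6, 49.2; 90.0: 48.9, 48.7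
- green (time / min: left-handed substrate / %, right-handed substrate / %): 12.0: 48.6, 49.1; 25.0: 46.9, 47.9; 40.0: 47.3, 47.1; 50.0: 47.5, 47.3; 60.0: 46.6, 46.7; 80.0: 47.0, 47.4; 90.0: 46.4, 46.6

(each reading ± 0.3 percentage points)

- free catalyst is single-handed; left-handed substrate and right-handed substrate are mirror images of each other, charged as a racemate, each of them at the stated concentration
- what was read earlier has a scatter of 0.3 percentage points, one standard deviation
- an excess is the difference of the two amounts in percent of their sum
- an excess is below zero if the other one leads

1. part of the left-handed substrate and right-handed substrate charged together that has reacted at 2.5 h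
2. excess of left-handed product over right-handed product in the product at 2.5 h
3. excess of right-handed substrate over left-handed substrate among what is left of the two at 2.5 h

I follow one catalyst molecule: at its first fork the impurity may take it, and if it escapes, each later fork is another turnover or its loss. So I carry N, the product made per catalyst molecule that the impurity leaves, a turnover number. The extra catalyst of the green run over the grey run gives N = 6.21.

But this assumes that the impurity takes one catalyst each. I check that from the grey run: its product, divided by N, puts zero product at 17.3 mM of catalyst, and the impurity charged is 17 mM, so these readings bear the assumption. For the flask I get 10.2 % reacted.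

Which hand reacts faster I cannot read. In the green run the right-handed substrate leads on average by 0.26 percentage points, and the scatter of that mean of 7 differences is 0.16 points, so I take the lead as no firm reading. Such a gap also reports on the product only while each substrate keeps its hand.

The forecast gives 9.7 % reacted, a little below my figure, with product excess 4 % and substrate excess 0.43 %; its ground for the stop is “Each run ends early, so catalyst is being lost.”

The flask gives 9.53 % reacted, product excess 42.0 % and substrate excess 0.0216 %, and its product excess stands far above the forecast's.

reagent + free catalyst + left-handed substrate → free catalyst + left-handed product (k = 0.00170 L² mol⁻² s⁻¹); reagent + free catalyst + right-handed substrate → free catalyst + right-handed product (k = 6.80 × 10⁻⁴ L² mol⁻² s⁻¹); left-handed substrate ⇌ right-handed substrate (k = 4.10 × 10⁻⁴ s⁻¹); reagent + free catalyst → spent catalyst A (k = 3.90 × 10⁻⁴ L mol⁻¹ s⁻¹); free catalyst + impurity → spent catalyst B (k = 1.40 L mol⁻¹ s⁻¹) Reckoned back, N is 5.78 in this flask and 5.16 in a neighbouring flask charged with 12 mol% catalyst, which reacts 26.6 %. In the flask at 0.220 h, left-handed substrate goes to product at 0.15 of the forward rate at which it turns into right-handed substrate, and the half-life of left-handed substrate by that forward step alone, 0.47 h, is short against 2.5 h. In the flask the two substrates end level at 45.2 % and 45.2 %, while the left-handed product stands at 6.76 % against 2.76 % of right-handed product.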